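The substrate is the clock of these flasks, and epsilon, delta and alpha differ in what it meets while it goes.

in all of them: solid second nucleophile 0.158 M

| flask | substrate | first nucleophile | remark | time |
|---|---|---|---|---|
| blue | 0.15 M | 0.375 M | run made earlier |  |
| red | 0.15 M | 0.19 M | run made earlier |  |
| green | 0.15 M | 0.75 M | run made earlier |  |
| epsilon | 0.15 M | 0.375 M (fed, over 10 min) | all else is in the flask from the start; the feed brings no volume worth counting | 25 min |
| delta | 0.15 M (fed, over 10 min) | 0.375 M | all else is in the flask from the start; the feed brings no volume worth counting | 25 min |
| alpha | 0.15 M | 0.375 M | everything together at the start | 25 min |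

| run | time / min | target / % | other capture product / % | substrate / % |
|---|---|---|---|---|
| blue | 5.00 | 51 | 28 | 14 |
| blue | 10.0 | 53 | 36 | 5 |
| blue | 15.0 | 58 | 41 | 1 |
| blue | 20.0 | 60 | 41 | 2 |
| blue | 25.0 | 58 | 42 | 0 |
| red | 2.50 | 32 | 22 | 31 |
| red | 8.00 | 42 | 42 | 6 |
| red | 15.0 | 41 | 53 | 1 |
| red | 20.0 | 45 | 56 | 0 |
| red | 30.0 | 46 | 57 | 1 |
| green | 6.00 | 63 | 19 | 8 |
| green | 12.0 | 69 | 26 | 2 |
| green | 20.0 | 73 | 27 | 1 |
| green | 25.0 | 71 | 25 | 0 |
| green | 30.0 | 70 | 29 | 0 |

(standard deviation of a reading: 1.5 percentage points)

- at the start none of the solid second nucleophile is in solution
- a reading or a percentage of target counts all its forms, free or not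
- a reading of substrate is of its free form alone

1. which flask leads in share of target in target plus other capture product ("all alike" within 1.5 percentage points) (epsilon / delta / alpha / all alike)
2. share of target in target plus other capture product at the end, epsilon
3. share of target in target plus other capture product at the end, delta
4. share of target in target plus other capture product at the end, alpha

In the first minutes of the blue run the reading of free substrate at 5.00 min gives a lifetime τ, the time for a fall by the factor e, of 2.54 min. The first reading of the red run, at half the first nucleophile, gives 2.13 min, so these two readings show no faster loss of substrate with more first nucleophile.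

In the middle the capture changes: by 5.00 min the blue run holds target over other capture product at 1.82, but what forms afterwards comes at 0.500. I read this as solid second nucleophile entering solution.

At the end the readings stand still within their scatter, so I take the last ratio r of target to other capture product and draw a straight line through the red and green runs. It rises by 2.87 L mol⁻¹; this rise of r per molar of first nucleophile charged is a selectivity factor, which I call the slope g. The line starts at 0.262. For the blue run, which the line did not use, it gives a share of 57.2% against a reading of 58.0%, and alpha repeats blue.

In epsilon the feed lasts longer than τ, so I estimate that the decaying substrate meets on average what has been fed in one lifetime, 0.0954 M. My line then gives epsilon 34.9%. I expect delta to fall between epsilon and alpha.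

The forecast says alpha leads, with 38% for epsilon, 44% for delta and 58% for alpha, on the ground that “Final share rises with first nucleophile”. For epsilon it stands above my figure.

The flasks give 31.1% for epsilon, 43.6% for delta and 58.3% for alpha, so alpha leads.

    second nucleophile + intermediate → other capture product (k = 16.9 L mol⁻¹ s⁻¹)
    substrate + target ⇌ idle adduct, settled at all times (K = 15.6 L mol⁻¹)
    substrate ⇌ intermediate (K = 0.0740, k = 0.00810 s⁻¹)
    first nucleophile + intermediate → target (k = 1.92 L mol⁻¹ s⁻¹)
    solid second nucleophile ⇌ second nucleophile, rate k5*(cs5 - [second nucleophile]) while solid is left; crystals form when [second nucleophile] > cs5 (solubility = 0.0670 M, k = 0.00823 s⁻¹)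

Epsilon's mean first nucleophile over the first 10 min is 0.157 M, yet read back through g its ratio corresponds to a charge of 0.0662 M, less than that mean. For a neighbour of alpha charged with 0.22 M of first nucleophile, g gives 47.2%, and that flask ends at 47.2%.

The readings were generated by integration on assumed constants; scatter was added.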